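## Retrosynthetic overview
1. Feature: in the all-trans cyclobutane, Ca and Cd carry the two 2-aminoimidazol-4-yl rings and Cb and Cc carry the two CH2NH-acyl arms. The bond Ca–Cb joins a heteroaryl-bearing carbon to a carbon whose arm is a reduced carboxyl group, so Cb–Cc–Cd–Ca are C2–C3–C4–C5 of a prolinate-type pyrrolidine from which only the nitrogen has to be removed.
2. Late disconnections: both pyrrole-2-carboxamide N–C(O) bonds (last step); aminoimidazole ring B at Cd (acetyl → bromoketone → Boc-guanidine); the 2-NH2 of imidazole ring A (C2 lithiation, azide transfer); the CH2N arms (ester → alcohol → azide).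
3. Key disconnection: Ca–Cb, formed by N-amination of pyrrolidine 8 to a 1,1-diazene and loss of N2.
4. Pyrrolidine 8 comes from an exo-selective copper-catalysed asymmetric (3+2) cycloaddition of the glycine imine of an N-sulfamoyl imidazole-4-carbaldehyde with methyl (E)-4-oxopent-2-enoate, followed by ketalisation and inversion at C2.
5. Ring order: imidazole ring A (bought) → pyrrolidine → cyclobutane → aminoimidazole ring B → pyrroles (bought, attached last).

Key step: step 6

Assumption: (R)-DTBM-SEGPHOS is taken to be the ligand antipode that delivers (5S)-6. If the sense of induction is the opposite, the (S)-ligand is used and nothing else changes.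
Remark: 17, 19 and 21 carry three azido groups and are to be kept in solution, cold, dark and on small scale.

## Route

Step 1
Reactants: 1 1H-imidazole-4-carbaldehyde
Product: 2 4-formyl-N,N-dimethylimidazole-1-sulfonamide
Conditions: Me2NSO2Cl (1.2 equiv), Et3N (1.5 equiv), CH2Cl2, rt
Reagents that add atoms: N,N-dimethylsulfamoyl chloride, CN(C)S(=O)(=O)Cl
Why: N-Sulfonylation of the imidazole settles on the less hindered 1,4-isomer under the reversible amine-base conditions; dimethylsulfamoyl is preferred to tosyl because it is not transferred to ammonia, methoxide or hydride in steps 5–7, makes N3 non-basic and later directs lithiation to C2.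

Step 2
Reactants: 2 4-formyl-N,N-dimethylimidazole-1-sulfonamide; 3 glycine methyl ester hydrochloride
Product: 4 methyl (E)-N-{[1-(dimethylsulfamoyl)imidazol-4-yl]methylidene}glycinate
Conditions: Et3N (1.05 equiv), MgSO4, CH2Cl2, rt
Reagents that add atoms: none
Why: Condensation of an aldehyde with a primary amine gives the (E)-aldimine, driven by the drying agent, and the crude imine is used at once.

Step 3
Reactants: 4 methyl (E)-N-{[1-(dimethylsulfamoyl)imidazol-4-yl]methylidene}glycinate; 5 methyl (E)-4-oxopent-2-enoate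
Product: 6 dimethyl (2R,3S,4S,5S)-4-acetyl-5-[1-(dimethylsulfamoyl)imidazol-4-yl]pyrrolidine-2,3-dicarboxylate (exo adduct: 2,5-cis, 2,3-cis, 3,4-trans, 4,5-trans)
Conditions: Cu(MeCN)4PF6 (5 mol %), (R)-DTBM-SEGPHOS (5.5 mol %), Et3N (15 mol %), THF, −20 °C
Reagents that add atoms: none
Why: In this catalytic asymmetric 1,3-dipolar cycloaddition of an N,O-chelated azomethine ylide of monovalent copper, the nucleophilic glycine carbon adds β to the ketone (the stronger acceptor) and so places ester, ester, acetyl and imidazolyl on C2 to C5, the W-shaped ylide fixes 2,5-cis, the (E)-alkene fixes 3,4-trans, the bulky bisphosphine enforces the exo approach (4,5-trans), and its chirality selects the ylide face and hence (5S).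

Step 4
Reactants: 6 exo adduct
Product: 7 dimethyl (2R,3S,4S,5S)-5-[1-(dimethylsulfamoyl)imidazol-4-yl]-4-(2-methyl-1,3-dioxolan-2-yl)pyrrolidine-2,3-dicarboxylate
Conditions: HOCH2CH2OH (10 equiv), HC(OMe)3 (3 equiv), TsOH·H2O (1.3 equiv), CH2Cl2, 40 °C; aq NaHCO3
Reagents that add atoms: ethylene glycol, OCCO
Why: Acid-catalysed ketalisation with an orthoester as water scavenger is run on the pyrrolidinium tosylate so that the NH is not formylated; the mask is needed because a free methyl ketone would condense with ammonia and be captured by the iodonitrene or α-oxidised by trivalent iodine in step 6, and as a β-amino ketone it would open by retro-aza-Michael reaction in step 5, while C4 already sits trans to both neighbours and is not disturbed.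

Step 5
Reactants: 7 2,5-cis ketal pyrrolidine
Product: 8 dimethyl (2S,3S,4S,5S)-5-[1-(dimethylsulfamoyl)imidazol-4-yl]-4-(2-methyl-1,3-dioxolan-2-yl)pyrrolidine-2,3-dicarboxylate (all-trans)
Conditions: NaOMe (0.3 equiv), MeOH, 0 °C to rt; chromatography, recovered 7 resubmitted
Reagents that add atoms: none
Why: This is a thermodynamic epimerisation through the C2 ester enolate: only C2 and C3 are enolisable, C3 is already trans to the bulky ketal carbon on C4, and inversion at C2 removes the cis-vicinal diester contact, so the all-trans isomer should dominate at equilibrium against the fixed centres C4 and C5.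

Step 6
Reactants: 8 all-trans pyrrolidine
Product: 10 dimethyl (1S,2S,3R,4R)-4-[1-(dimethylsulfamoyl)imidazol-4-yl]-3-(2-methyl-1,3-dioxolan-2-yl)cyclobutane-1,2-dicarboxylate (all-trans), via 1,1-diazene 9 (not isolated)
Conditions: PhI(OH)OTs (2.5 equiv), NH2CO2NH4 (8 equiv), CF3CH2OH, 80 °C, sealed tube
Reagents that add atoms: ammonium carbamate, NC(=O)[O-].[NH4+] (its nitrogen enters only the transient 1,1-diazene 9 and leaves again in N2; nothing is added to 10)
Why: PhI(OH)OTs and ammonia released from the carbamate form an electrophilic iodonitrene that aminates the pyrrolidine nitrogen of 8, loss of iodobenzene gives the 1,1-diazene 9, and this extrudes N2 to a singlet 1,4-biradical centred on C2 (ester-stabilised) and C5 (imidazolyl-stabilised). The closest known reaction type is the iodonitrene-mediated ring contraction of NH-pyrrolidines bearing a 2-ester and a 5-aryl group to cyclobutanes, applied here with a sulfonylated imidazol-4-yl group in place of the aryl group. The four-membered ring closes by intramolecular recombination of the two radical termini, which forms Ca–Cb from C5 and C2 (five-to-four ring contraction). Ca and Cb take over the configurations of C5 and C2 with retention because the singlet pair collapses faster than its C–C bonds rotate, Cc and Cd are spectators, and the alternating array of 8 lets the termini meet without building any cis contact. The step needs amination at the ring NH rather than at imidazole N3 and no oxidation of the heteroarene, which the electron-withdrawing sulfamoyl group secures, and it needs an inert carbonyl function at Cd, which the dioxolane secures. It also needs recombination to outrun β-scission into dimethyl fumarate and a vinylimidazole, which the short lifetime of the doubly stabilised singlet pair in the hydrogen-bonding solvent should favour.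

Step 7
Reactants: 10 cyclobutane diester
Product: 11 all-trans 4-[2,3-bis(hydroxymethyl)-4-(2-methyl-1,3-dioxolan-2-yl)cyclobutyl]-N,N-dimethylimidazole-1-sulfonamide (ring carbons configured as in 10)
Conditions: i-Bu2AlH (6 equiv), CH2Cl2, −78 to 0 °C; aq potassium sodium tartrate
Reagents that add atoms: none
Why: Hydride reduction takes both esters to primary alcohols, the reagent leaves N-sulfamoylimidazoles and dioxolanes intact at low temperature, and the ring stereocentres are not affected.

Step 8
Reactants: 11 diol
Product: 12 bis(tert-butyldimethylsilyl) ether of 11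
Conditions: TBSCl (2.5 equiv), imidazole (5 equiv), DMF, rt
Reagents that add atoms: tert-butyldimethylsilyl chloride, CC(C)(C)[Si](C)(C)Cl
Why: Silyl ether formation removes the acidic OH groups ahead of the organolithium step.

Step 9
Reactants: 12 bis-silyl ether
Product: 14 2-azidoimidazole derivative of 12 (azide on C2 of ring A), via 2-lithioimidazole 13 (not isolated)
Conditions: n-BuLi (1.15 equiv), THF, −78 °C; TsN3 (1.3 equiv), −78 °C to rt; aq NH4Cl; exclusion of light
Reagents that add atoms: tosyl azide, Cc1ccc(cc1)S(=O)(=O)N=[N+]=[N-]; n-butyllithium, [Li]CCCC (lithium of the transient 13 only)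
Why: Directed lithiation at C2, the most acidic position of a 1-sulfamoylimidazole, followed by electrophilic azidation with tosyl azide (a triazenide that loses sulfinate) installs the future 2-amino nitrogen of ring A at a stage free of electrophilic groups.

Step 10
Reactants: 14 azido bis-silyl ether ketal
Product: 15 all-trans 4-[2-acetyl-3,4-bis(hydroxymethyl)cyclobutyl]-2-azido-N,N-dimethylimidazole-1-sulfonamide
Conditions: 2 M aq HCl/THF (1:1), rt
Reagents that add atoms: water, O
Why: Acid hydrolysis cleaves both primary silyl ethers and the dioxolane in one operation, the sulfamoyl group needs hot acid and stays, and a hemiketal cannot form because it would be trans-fused to the cyclobutane.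

Step 11
Reactants: 15 keto diol
Product: 16 bis(methanesulfonate) of 15
Conditions: MsCl (2.6 equiv), Et3N (4 equiv), CH2Cl2, 0 °C
Reagents that add atoms: methanesulfonyl chloride, CS(=O)(=O)Cl
Why: O-Sulfonylation activates both primary alcohols, and closure to a cyclic ether is blocked by the trans arrangement of the two arms.

Step 12
Reactants: 16 dimesylate
Product: 17 all-trans 4-[2-acetyl-3,4-bis(azidomethyl)cyclobutyl]-2-azido-N,N-dimethylimidazole-1-sulfonamide
Conditions: NaN3 (5 equiv), DMF, 55 °C
Reagents that add atoms: sodium azide, [Na+].[N-]=[N+]=[N-]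
Why: Twofold SN2 displacement occurs at unhindered primary carbons outside the ring, and the only enolisable ring carbon (Cd) already holds its thermodynamic trans position.

Step 13
Reactants: 17 keto triazide
Product: 19 all-trans 2-azido-4-[2,3-bis(azidomethyl)-4-(bromoacetyl)cyclobutyl]-N,N-dimethylimidazole-1-sulfonamide, via silyl enol ether 18 (not isolated)
Conditions: LiN(SiMe3)2 (1.1 equiv), Me3SiCl (1.5 equiv), THF, −78 °C; then NBS (1.05 equiv), −78 to 0 °C
Reagents that add atoms: N-bromosuccinimide, O=C1CCC(=O)N1Br; chlorotrimethylsilane, C[Si](C)(C)Cl (silyl group of the transient 18 only)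
Why: Kinetic deprotonation takes the methyl protons rather than the ring methine (whose enolate would put an exocyclic double bond on the cyclobutane), in situ silylation gives the terminal silyl enol ether, and its bromination with NBS is far faster than attack on the doubly deactivated ring A, at a stage where no pyrrole or free aminoimidazole is present.

Step 14
Reactants: 19 bromoketone; 20 N-Boc-guanidine
Product: 21 tert-butyl 2-amino-4-{all-trans-2-[2-azido-1-(dimethylsulfamoyl)imidazol-4-yl]-3,4-bis(azidomethyl)cyclobutyl}imidazole-1-carboxylate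
Conditions: 20 (3.5 equiv), DMF, rt
Reagents that add atoms: none
Why: Condensation of an α-haloketone with N-Boc-guanidine (N-alkylation, cyclisation on the ketone, dehydration) is the standard 2-aminoimidazole annulation and gives ring B as its 1-Boc derivative, while ring A cannot be alkylated as long as it bears the sulfamoyl group.

Step 15
Reactants: 21 triazide
Product: 23 all-trans 4,4'-[3,4-bis(aminomethyl)cyclobutane-1,2-diyl]bis(1H-imidazol-2-amine) tetrahydrochloride, via protected triamine 22 (not isolated)
Conditions: H2 (1 atm), Pd/C, MeOH, rt; filter; 4 M aq HCl, reflux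
Reagents that add atoms: hydrogen chloride, Cl
Why: Catalytic hydrogenation reduces the two alkyl azides and the heteroaryl azide to amines, and hot aqueous acid then removes Boc (including any that has migrated to a primary amine) and hydrolyses the sulfamoyl group to give the stable tetrahydrochloride.

Step 16
Reactants: 23 tetraamine tetrahydrochloride; 24 2,2,2-trichloro-1-(1H-pyrrol-2-yl)ethanone
Product: 25 N,N'-{[(1R,2R,3S,4S)-3,4-bis(2-amino-1H-imidazol-4-yl)cyclobutane-1,2-diyl]bis(methylene)}bis(1H-pyrrole-2-carboxamide) (target)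
Conditions: 24 (2.1 equiv), Na2CO3 (6 equiv), DMF, rt
Reagents that add atoms: none
Why: In this amide formation with a trichloromethyl ketone as acyl donor (haloform-type acyl transfer), the primary alkylamines are acylated irreversibly while the guanidine-like 2-aminoimidazoles are poor acyl acceptors, a selectivity established for aminoalkyl-2-aminoimidazoles, and no stereocentre is touched.

## Compound list
1 | 1H-imidazole-4-carbaldehyde | O=Cc1c[nH]cn1 | starting material
2 | 4-formyl-N,N-dimethylimidazole-1-sulfonamide | CN(C)S(=O)(=O)n1cnc(C=O)c1 | intermediate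
3 | glycine methyl ester hydrochloride | COC(=O)CN.Cl | starting material
4 | methyl (E)-N-{[1-(dimethylsulfamoyl)imidazol-4-yl]methylidene}glycinate | CN(C)S(=O)(=O)n1cnc(/C=N/CC(=O)OC)c1 | intermediate
5 | methyl (E)-4-oxopent-2-enoate | COC(=O)/C=C/C(C)=O | starting material
6 | dimethyl (2R,3S,4S,5S)-4-acetyl-5-[1-(dimethylsulfamoyl)imidazol-4-yl]pyrrolidine-2,3-dicarboxylate | CN(C)S(=O)(=O)n1cnc(c1)[C@H]2N[C@@H](C(=O)OC)[C@@H](C(=O)OC)[C@@H]2C(C)=O | intermediate
7 | dimethyl (2R,3S,4S,5S)-5-[1-(dimethylsulfamoyl)imidazol-4-yl]-4-(2-methyl-1,3-dioxolan-2-yl)pyrrolidine-2,3-dicarboxylate | CN(C)S(=O)(=O)n1cnc(c1)[C@H]2N[C@@H](C(=O)OC)[C@@H](C(=O)OC)[C@@H]2C3(C)OCCO3 | intermediate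
8 | dimethyl (2S,3S,4S,5S)-5-[1-(dimethylsulfamoyl)imidazol-4-yl]-4-(2-methyl-1,3-dioxolan-2-yl)pyrrolidine-2,3-dicarboxylate (all-trans, key precursor) | CN(C)S(=O)(=O)n1cnc(c1)[C@H]2N[C@H](C(=O)OC)[C@@H](C(=O)OC)[C@@H]2C3(C)OCCO3 | intermediate
9 | 1,1-diazene of 8 (not isolated) | CN(C)S(=O)(=O)n1cnc(c1)[C@H]2[N+](=[N-])[C@H](C(=O)OC)[C@@H](C(=O)OC)[C@@H]2C3(C)OCCO3 | intermediate
10 | dimethyl (1S,2S,3R,4R)-4-[1-(dimethylsulfamoyl)imidazol-4-yl]-3-(2-methyl-1,3-dioxolan-2-yl)cyclobutane-1,2-dicarboxylate (all-trans, key product) | CN(C)S(=O)(=O)n1cnc(c1)[C@H]2[C@H](C(=O)OC)[C@@H](C(=O)OC)[C@@H]2C3(C)OCCO3 | intermediate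
11 | all-trans 4-[2,3-bis(hydroxymethyl)-4-(2-methyl-1,3-dioxolan-2-yl)cyclobutyl]-N,N-dimethylimidazole-1-sulfonamide | CN(C)S(=O)(=O)n1cnc(c1)[C@H]2[C@H](CO)[C@@H](CO)[C@@H]2C3(C)OCCO3 | intermediate
12 | bis(tert-butyldimethylsilyl) ether of 11 | CN(C)S(=O)(=O)n1cnc(c1)[C@H]2[C@H](CO[Si](C)(C)C(C)(C)C)[C@@H](CO[Si](C)(C)C(C)(C)C)[C@@H]2C3(C)OCCO3 | intermediate
13 | 2-lithioimidazole derived from 12 (not isolated) | CN(C)S(=O)(=O)n1c([Li])nc(c1)[C@H]2[C@H](CO[Si](C)(C)C(C)(C)C)[C@@H](CO[Si](C)(C)C(C)(C)C)[C@@H]2C3(C)OCCO3 | intermediate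
14 | 2-azidoimidazole derivative of 12 | CN(C)S(=O)(=O)n1c(N=[N+]=[N-])nc(c1)[C@H]2[C@H](CO[Si](C)(C)C(C)(C)C)[C@@H](CO[Si](C)(C)C(C)(C)C)[C@@H]2C3(C)OCCO3 | intermediate
15 | all-trans 4-[2-acetyl-3,4-bis(hydroxymethyl)cyclobutyl]-2-azido-N,N-dimethylimidazole-1-sulfonamide | CN(C)S(=O)(=O)n1c(N=[N+]=[N-])nc(c1)[C@H]2[C@H](CO)[C@@H](CO)[C@@H]2C(C)=O | intermediate
16 | bis(methanesulfonate) of 15 | CN(C)S(=O)(=O)n1c(N=[N+]=[N-])nc(c1)[C@H]2[C@H](COS(C)(=O)=O)[C@@H](COS(C)(=O)=O)[C@@H]2C(C)=O | intermediate
17 | all-trans 4-[2-acetyl-3,4-bis(azidomethyl)cyclobutyl]-2-azido-N,N-dimethylimidazole-1-sulfonamide | CN(C)S(=O)(=O)n1c(N=[N+]=[N-])nc(c1)[C@H]2[C@H](CN=[N+]=[N-])[C@@H](CN=[N+]=[N-])[C@@H]2C(C)=O | intermediate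
18 | terminal trimethylsilyl enol ether of 17 (not isolated) | CN(C)S(=O)(=O)n1c(N=[N+]=[N-])nc(c1)[C@H]2[C@H](CN=[N+]=[N-])[C@@H](CN=[N+]=[N-])[C@@H]2C(=C)O[Si](C)(C)C | intermediate
19 | all-trans 2-azido-4-[2,3-bis(azidomethyl)-4-(bromoacetyl)cyclobutyl]-N,N-dimethylimidazole-1-sulfonamide | CN(C)S(=O)(=O)n1c(N=[N+]=[N-])nc(c1)[C@H]2[C@H](CN=[N+]=[N-])[C@@H](CN=[N+]=[N-])[C@@H]2C(=O)CBr | intermediate
20 | N-Boc-guanidine | CC(C)(C)OC(=O)NC(N)=N | starting material
21 | tert-butyl 2-amino-4-{all-trans-2-[2-azido-1-(dimethylsulfamoyl)imidazol-4-yl]-3,4-bis(azidomethyl)cyclobutyl}imidazole-1-carboxylate | CN(C)S(=O)(=O)n1c(N=[N+]=[N-])nc(c1)[C@H]2[C@H](CN=[N+]=[N-])[C@@H](CN=[N+]=[N-])[C@@H]2c3cn(C(=O)OC(C)(C)C)c(N)n3 | intermediate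
22 | protected triamine from 21 (all three azides reduced; not isolated) | CN(C)S(=O)(=O)n1c(N)nc(c1)[C@H]2[C@H](CN)[C@@H](CN)[C@@H]2c3cn(C(=O)OC(C)(C)C)c(N)n3 | intermediate
23 | all-trans 4,4'-[3,4-bis(aminomethyl)cyclobutane-1,2-diyl]bis(1H-imidazol-2-amine) tetrahydrochloride | Nc1nc(c[nH]1)[C@H]2[C@H](CN)[C@@H](CN)[C@@H]2c3c[nH]c(N)n3.Cl.Cl.Cl.Cl | intermediate
24 | 2,2,2-trichloro-1-(1H-pyrrol-2-yl)ethanone | O=C(c1ccc[nH]1)C(Cl)(Cl)Cl | starting material
25 | N,N'-{[(1R,2R,3S,4S)-3,4-bis(2-amino-1H-imidazol-4-yl)cyclobutane-1,2-diyl]bis(methylene)}bis(1H-pyrrole-2-carboxamide) | Nc1ncc([C@H]2[C@H](CNC(=O)c3ccc[nH]3)[C@@H](CNC(=O)c3ccc[nH]3)[C@@H]2c2cnc(N)[nH]2)[nH]1 | target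

## Count and risks
Total step count: 16. Longest linear sequence: 16 steps, from 1 to 25.

Step 6 (nitrogen deletion) is the most likely to fail. The 1,4-biradical may fragment by β-scission into two alkenes, the heteroarene may be oxidised, or the dioxolane may solvolyse at 80 °C before the ring closes. The fallback generates the diazene stepwise and cold, without ammonia, acid or heat. It sets out from 8. Nitrosation (t-BuONO, CH2Cl2) gives the N-nitrosopyrrolidine F1, and reduction (Zn, AcOH/MeOH, 0 °C) gives the N-aminopyrrolidine F2. Oxidation of this 1,1-disubstituted hydrazine (PhI(OAc)2, CH2Cl2, −40 °C to rt) produces 9, which loses N2. This classical hydrazine oxidation comes back to the route at 10.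

Step 5 (inversion at C2) is the second risk. The equilibrium may not lie far enough on the 2,5-trans side, or methoxide may slowly attack the sulfamoyl group or scramble C3. The fallback postpones the inversion and sets out from 7. The 2,5-cis pyrrolidine is contracted under the conditions of step 6 to the cyclobutane with a cis,cis-flanked Cb ester F3. NaOMe in MeOH then epimerises Cb, where relief of two cis contacts on a four-membered ring gives a larger driving force and no amine is left to take part in side reactions. This comes back to the route at 10.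

Step 3 (cycloaddition) is the third risk. Chelation of copper by imidazole N3 together with the imine nitrogen may compete with the N,O-chelate and erode exo/endo and facial selectivity. The fallback gives up kinetic control of the relative configuration and sets out from 4 and 5. An endo-selective catalyst (AgOAc with a chiral ferrocenyl P,S-ligand) sets C2 and C5 in the same sense and gives the endo adduct F4, alone or mixed with 6. DBU in MeOH then inverts C4, C3 and C2 one after the other, each passing through an isomer with a single cis contact, against the fixed C5, and funnels all isomers into the all-trans acetylpyrrolidine F5. Ketalisation as in step 4 comes back to the route at 8.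

Further compounds
F1 | step 6 | dimethyl (2S,3S,4S,5S)-5-[1-(dimethylsulfamoyl)imidazol-4-yl]-4-(2-methyl-1,3-dioxolan-2-yl)-1-nitrosopyrrolidine-2,3-dicarboxylate | CN(C)S(=O)(=O)n1cnc(c1)[C@H]2N(N=O)[C@H](C(=O)OC)[C@@H](C(=O)OC)[C@@H]2C3(C)OCCO3
F2 | step 6 | dimethyl (2S,3S,4S,5S)-1-amino-5-[1-(dimethylsulfamoyl)imidazol-4-yl]-4-(2-methyl-1,3-dioxolan-2-yl)pyrrolidine-2,3-dicarboxylate | CN(C)S(=O)(=O)n1cnc(c1)[C@H]2N(N)[C@H](C(=O)OC)[C@@H](C(=O)OC)[C@@H]2C3(C)OCCO3
F3 | step 5 | dimethyl (1R,2S,3R,4R)-4-[1-(dimethylsulfamoyl)imidazol-4-yl]-3-(2-methyl-1,3-dioxolan-2-yl)cyclobutane-1,2-dicarboxylate | CN(C)S(=O)(=O)n1cnc(c1)[C@H]2[C@@H](C(=O)OC)[C@@H](C(=O)OC)[C@@H]2C3(C)OCCO3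
F4 | step 3 | dimethyl (2R,3R,4R,5S)-4-acetyl-5-[1-(dimethylsulfamoyl)imidazol-4-yl]pyrrolidine-2,3-dicarboxylate (endo adduct) | CN(C)S(=O)(=O)n1cnc(c1)[C@H]2N[C@@H](C(=O)OC)[C@H](C(=O)OC)[C@H]2C(C)=O
F5 | step 3 | dimethyl (2S,3S,4S,5S)-4-acetyl-5-[1-(dimethylsulfamoyl)imidazol-4-yl]pyrrolidine-2,3-dicarboxylate (all-trans) | CN(C)S(=O)(=O)n1cnc(c1)[C@H]2N[C@H](C(=O)OC)[C@@H](C(=O)OC)[C@@H]2C(C)=O
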